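**Assumption (one line):** positions carry daucane numbers (C1 = quaternary C–Me, C2 = CH–OAc, C4 = C(OH)i-Pr, C5 = ring-fusion CH, C6 = CH–O-anisoyl, C8=C9 alkene, C10 = CH–OH), β is the face of the C1 methyl group of the target, and the (S,R,R)-phosphoramidite is taken to deliver methyl in the sense established for this monoketal enone in prostaglandin work (otherwise its antipode is used).

## Retrosynthetic overview

1. The C10 carbinol comes from Luche reduction of a C8=C9–C10 enone, made by allylic C–H oxidation of the dauc-8-ene; the C6 anisoate/C4–OH pair comes from DDQ opening of a 4,6-O-(p-methoxybenzylidene) acetal.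
2. The seven-membered ring is closed by RCM of a C1-allyl/C6-methallyl diene (C8=C9).
3. Key disconnection: the C4–O bond, made by a p-anisaldehyde hemiacetal-relayed oxa-Michael addition from the C6 hydroxyl onto a 3-isopropylcyclopent-2-enone; this sets C4, and the aldehyde later becomes the anisoyl group.
4. The enone comes from isopropyl addition/deketalisation–dehydration and α′-allylation (C1); the C1 methyl, C5 and C6 come from a catalytic asymmetric methyl conjugate addition/aldol on cyclopentenedione monoketal with 3-methylbut-3-enal.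
5. Ring order: cyclopentane (commercial cyclopent-4-ene-1,3-dione) → temporary 1,3-dioxane → cycloheptene.

## Route

Step 1
Reactants: 1 cyclopent-4-ene-1,3-dione; 2 2,2-dimethylpropane-1,3-diol
Product: 3 8,8-dimethyl-6,10-dioxaspiro[4.5]dec-3-en-2-one
Conditions: p-TsOH (cat.), benzene, Dean–Stark, stopped at the mono-ketal
Reagents that add atoms: none
Why: Acid-catalysed ketalisation of a symmetrical enedione; after the first ketal forms, the remaining carbonyl is an ordinary, more hindered enone and does not ketalise further, and no stereocentre is formed.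

Step 2
Reactants: 4 3-methylbut-3-en-1-ol
Product: 5 3-methylbut-3-enal
Conditions: Dess–Martin periodinane, CH2Cl2, 0 °C; used at once as a cold solution
Reagents that add atoms: none
Why: Dess–Martin oxidation under non-basic conditions gives the β,γ-unsaturated aldehyde without isomerisation to the conjugated 3-methylbut-2-enal.

Step 3
Reactants: 3 8,8-dimethyl-6,10-dioxaspiro[4.5]dec-3-en-2-one; 5 3-methylbut-3-enal
Product: 7 (3S,4R)-3-[(1S)-1-hydroxy-3-methylbut-3-en-1-yl]-4,8,8-trimethyl-6,10-dioxaspiro[4.5]decan-2-one, via methylzinc enolate 6 (not isolated)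
Conditions: ZnMe2 (1.5 equiv), Cu(OTf)2 (3 mol%), (S,R,R)-binaphthol/bis(1-phenylethyl)amine phosphoramidite (6 mol%), toluene, −30 °C; then 5, −30 °C; aq. NH4Cl
Reagents that add atoms: dimethylzinc, C[Zn]C
Why: Copper-catalysed asymmetric conjugate addition (Feringa-type tandem addition–aldol) sets the C1 methyl centre by ligand control; the zinc enolate then adds to 5 trans to that methyl through a Zimmerman–Traxler chair, giving the C5/C6 anti aldol (the minor syn carbinol epimer is removed by chromatography).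

Step 4
Reactants: 7 (3S,4R)-3-[(1S)-1-hydroxy-3-methylbut-3-en-1-yl]-4,8,8-trimethyl-6,10-dioxaspiro[4.5]decan-2-one
Product: 9 (4R,5R)-4-[(1S)-1-hydroxy-3-methylbut-3-en-1-yl]-5-methyl-3-(propan-2-yl)cyclopent-2-en-1-one, via tertiary carbinol 8 (not isolated)
Conditions: i-PrLi (3 equiv), CeCl3, THF, −78 °C; then 2 M HCl, THF, 23 °C, short exposure
Reagents that add atoms: isopropyllithium, [Li]C(C)C; water, O
Why: Organocerium 1,2-addition to the hindered, enolisable ketone, then acid hydrolysis of the ketal and E1cB-type dehydration of the tertiary β-hydroxy ketone give the conjugated cyclopentenone (Stork–Danheiser-type carbonyl transposition); C5 and C6 are untouched, the C1 epimers converge in step 5, and the C3=C4 enone lets C1 be quaternised without β-elimination at C4.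

Step 5
Reactants: 9 (4R,5R)-4-[(1S)-1-hydroxy-3-methylbut-3-en-1-yl]-5-methyl-3-(propan-2-yl)cyclopent-2-en-1-one
Product: 11 (4S,5R)-4-[(1S)-1-hydroxy-3-methylbut-3-en-1-yl]-5-methyl-3-(propan-2-yl)-5-(prop-2-en-1-yl)cyclopent-2-en-1-one, via dilithium alkoxide enolate 10 (not isolated)
Conditions: LiN(i-Pr)2 (2.3 equiv), THF, −78 °C; allyl bromide, DMPU, −78 to −30 °C; aq. NH4Cl
Reagents that add atoms: allyl bromide, C=CCBr
Why: Kinetic α′-deprotonation gives the cross-conjugated alkoxide–enolate, which is C-allylated (enolate alkylation, C-selective as for Fráter–Seebach dianions) anti to the C5 side chain, setting the quaternary C1 with allyl α and methyl β.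

Step 6
Reactants: 11 (4S,5R)-4-[(1S)-1-hydroxy-3-methylbut-3-en-1-yl]-5-methyl-3-(propan-2-yl)-5-(prop-2-en-1-yl)cyclopent-2-en-1-one; 12 4-methoxybenzaldehyde
Product: 14 (2S,4S,4aS,5R,7aR)-2-(4-methoxyphenyl)-5-methyl-4-(2-methylprop-2-en-1-yl)-7a-(propan-2-yl)-5-(prop-2-en-1-yl)tetrahydro-4H-cyclopenta[d][1,3]dioxin-6(5H)-one, via hemiacetal 13 (not isolated)
Conditions: 12 (4 equiv), KN(SiMe3)2 (0.25 equiv), THF, −40 to −10 °C; AcOH quench at −40 °C
Reagents that add atoms: none
Why: Proposed new method: a hemiacetal-relayed oxa-Michael addition to a β,β-disubstituted cyclopentenone that forges a tertiary C–O bond — the C6 alkoxide adds reversibly to 12, and the hemiacetal oxygen, held on the β face by the C5–C6 bond, closes a six-membered ring onto C4 (6-exo) so that the C4–O bond can only form cis to the side chain without severe strain, the enolate is protonated at C3 and thermodynamic control places the aryl group equatorial, the adduct being held against retro-addition by the cis-fused acetal and the cold acidic quench; the closest known reaction type is the base-mediated benzaldehyde hemiacetal/oxa-conjugate addition of δ-hydroxy enoates and enones to syn-1,3-diol benzylidene acetals (Evans–Prunet type), shown only for β-monosubstituted acceptors and never with the aldehyde later serving as the acyl source.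

Step 7
Reactants: 14 (2S,4S,4aS,5R,7aR)-2-(4-methoxyphenyl)-5-methyl-4-(2-methylprop-2-en-1-yl)-7a-(propan-2-yl)-5-(prop-2-en-1-yl)tetrahydro-4H-cyclopenta[d][1,3]dioxin-6(5H)-one
Product: 16 (2S,4S,4aS,5R,6S,7aR)-2-(4-methoxyphenyl)-5-methyl-4-(2-methylprop-2-en-1-yl)-7a-(propan-2-yl)-5-(prop-2-en-1-yl)hexahydro-4H-cyclopenta[d][1,3]dioxin-6-yl acetate, via lithium C2 alkoxide 15 (not isolated)
Conditions: LiBH(s-Bu)3, THF, −78 °C; then Ac2O, DMAP, −78 to 0 °C; non-oxidative work-up
Reagents that add atoms: acetic anhydride, CC(=O)OC(C)=O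
Why: Substrate-controlled reduction in which the bulky hydride attacks the C2 ketone from the β face (the α face carries the C1 allyl and the C4 isopropyl groups), giving the 2α-alkoxide, which is acetylated in the same flask.

Step 8
Reactants: 16 (2S,4S,4aS,5R,6S,7aR)-2-(4-methoxyphenyl)-5-methyl-4-(2-methylprop-2-en-1-yl)-7a-(propan-2-yl)-5-(prop-2-en-1-yl)hexahydro-4H-cyclopenta[d][1,3]dioxin-6-yl acetate
Product: 17 4β,6α-(4-methoxybenzylidenedioxy)dauc-8-en-2α-yl acetate
Conditions: second-generation Hoveyda–Grubbs catalyst RuCl2(H2IMes)(=CH–C6H4-2-Oi-Pr) (5 mol%), toluene (5 mM), 80 °C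
Reagents that add atoms: none
Why: Ring-closing metathesis between the monosubstituted allyl and the 1,1-disubstituted methallyl alkene closes the trans-fused cycloheptene with its trisubstituted C8=C9 bond; no stereocentre is touched.

Step 9
Reactants: 17 4β,6α-(4-methoxybenzylidenedioxy)dauc-8-en-2α-yl acetate
Product: 19 2α-acetoxy-4β-hydroxydauc-8-en-6α-yl 4-methoxybenzoate, via cyclic ortho-acid 18 (not isolated)
Conditions: DDQ (1.5 equiv), CH2Cl2/pH 7 buffer (10:1), 0 to 23 °C
Reagents that add atoms: water, O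
Why: Oxidative opening of a p-methoxybenzylidene acetal — DDQ removes the benzylic acetal hydride, water adds, and the ortho-acid collapses to the less hindered secondary C6 ester and the free tertiary C4 alcohol (any tertiary ester equilibrates to the secondary one by 1,3-acyl shift).

Step 10
Reactants: 19 2α-acetoxy-4β-hydroxydauc-8-en-6α-yl 4-methoxybenzoate
Product: 20 2α-acetoxy-4β-hydroxy-10-oxodauc-8-en-6α-yl 4-methoxybenzoate
Conditions: Rh2(cap)4 (cap = caprolactamate, 1 mol%), t-BuOOH (5 equiv), K2CO3, CH2Cl2, 23 °C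
Reagents that add atoms: tert-butyl hydroperoxide, CC(C)(C)OO
Why: Radical allylic C–H oxidation (Doyle type) at C10, the allylic CH2 at the CH end of the trisubstituted alkene and remote from the electron-withdrawing C6 ester (the selectivity seen in 7-oxidation of 3-acyloxy-5-ene steroids), gives the conjugated enone.

Step 11
Reactants: 20 2α-acetoxy-4β-hydroxy-10-oxodauc-8-en-6α-yl 4-methoxybenzoate
Product: 21 2α-acetoxy-4β,10β-dihydroxydauc-8-en-6α-yl 4-methoxybenzoate (CNP0261832.1)
Conditions: NaBH4, CeCl3·7H2O, MeOH, −78 to −40 °C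
Reagents that add atoms: none
Why: Luche 1,2-reduction in which hydride attacks C10 from the α face, anti to the angular β-methyl on C1, giving the 10β-alcohol; the two esters survive at low temperature.

## Compound list

1 | cyclopent-4-ene-1,3-dione | O=C1CC(=O)C=C1 | starting material
2 | 2,2-dimethylpropane-1,3-diol | OCC(C)(C)CO | starting material
3 | 8,8-dimethyl-6,10-dioxaspiro[4.5]dec-3-en-2-one | O=C1C=CC2(C1)OCC(C)(C)CO2 | intermediate
4 | 3-methylbut-3-en-1-ol | CC(=C)CCO | starting material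
5 | 3-methylbut-3-enal | CC(=C)CC=O | intermediate
6 | methylzinc (4R)-4,8,8-trimethyl-6,10-dioxaspiro[4.5]dec-2-en-2-olate | C[Zn]OC1=C[C@@H](C)C2(C1)OCC(C)(C)CO2 | intermediate
7 | (3S,4R)-3-[(1S)-1-hydroxy-3-methylbut-3-en-1-yl]-4,8,8-trimethyl-6,10-dioxaspiro[4.5]decan-2-one (C5 side chain β, C1 methyl α) | C=C(C)C[C@H](O)[C@H]1C(=O)CC2(OCC(C)(C)CO2)[C@@H]1C | intermediate
8 | (2R,3S,4R)-3-[(1S)-1-hydroxy-3-methylbut-3-en-1-yl]-4,8,8-trimethyl-2-(propan-2-yl)-6,10-dioxaspiro[4.5]decan-2-ol (expected major C4 epimer; this centre is lost in the same step) | C=C(C)C[C@H](O)[C@H]1[C@](O)(C(C)C)CC2(OCC(C)(C)CO2)[C@@H]1C | intermediate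
9 | (4R,5R)-4-[(1S)-1-hydroxy-3-methylbut-3-en-1-yl]-5-methyl-3-(propan-2-yl)cyclopent-2-en-1-one (trans shown; the C1 epimer behaves identically) | C=C(C)C[C@H](O)[C@H]1C(C(C)C)=CC(=O)[C@@H]1C | intermediate
10 | dilithium alkoxide enolate of 9 (O–Li at C6, cross-conjugated C1=C2 enolate) | [Li]O[C@@H](CC(C)=C)[C@H]1C(C(C)C)=CC(O[Li])=C1C | intermediate
11 | (4S,5R)-4-[(1S)-1-hydroxy-3-methylbut-3-en-1-yl]-5-methyl-3-(propan-2-yl)-5-(prop-2-en-1-yl)cyclopent-2-en-1-one | C=C(C)C[C@H](O)[C@H]1C(C(C)C)=CC(=O)[C@]1(C)CC=C | intermediate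
12 | 4-methoxybenzaldehyde | COc1ccc(C=O)cc1 | starting material
13 | hemiacetal of 11 with 12 at the C6 oxygen (hemiacetal carbon epimeric) | COc1ccc(cc1)C(O)O[C@@H](CC(C)=C)[C@H]1C(C(C)C)=CC(=O)[C@]1(C)CC=C | intermediate
14 | (2S,4S,4aS,5R,7aR)-2-(4-methoxyphenyl)-5-methyl-4-(2-methylprop-2-en-1-yl)-7a-(propan-2-yl)-5-(prop-2-en-1-yl)tetrahydro-4H-cyclopenta[d][1,3]dioxin-6(5H)-one (cis-fused, aryl equatorial) | C=C(C)C[C@@H]1O[C@H](c2ccc(OC)cc2)O[C@@]3(C(C)C)CC(=O)[C@](C)(CC=C)[C@@H]13 | intermediate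
15 | lithium alkoxide of the C2 α-alcohol from 14 | C=C(C)C[C@@H]1O[C@H](c2ccc(OC)cc2)O[C@@]3(C(C)C)C[C@H](O[Li])[C@](C)(CC=C)[C@@H]13 | intermediate
16 | (2S,4S,4aS,5R,6S,7aR)-2-(4-methoxyphenyl)-5-methyl-4-(2-methylprop-2-en-1-yl)-7a-(propan-2-yl)-5-(prop-2-en-1-yl)hexahydro-4H-cyclopenta[d][1,3]dioxin-6-yl acetate | C=C(C)C[C@@H]1O[C@H](c2ccc(OC)cc2)O[C@@]3(C(C)C)C[C@H](OC(C)=O)[C@](C)(CC=C)[C@@H]13 | intermediate
17 | 4β,6α-(4-methoxybenzylidenedioxy)dauc-8-en-2α-yl acetate (trans-fused rings, 1β-methyl, 5α-H) | COc1ccc(cc1)[C@H]4O[C@H]2CC(C)=CC[C@@]3(C)[C@@H](OC(C)=O)C[C@@](O4)(C(C)C)[C@H]23 | intermediate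
18 | cyclic ortho-acid of 17 (2-hydroxy-2-(4-methoxyphenyl)-1,3-dioxane; ortho-acid carbon epimeric) | COc1ccc(cc1)C4(O)O[C@H]2CC(C)=CC[C@@]3(C)[C@@H](OC(C)=O)C[C@@](O4)(C(C)C)[C@H]23 | intermediate
19 | 2α-acetoxy-4β-hydroxydauc-8-en-6α-yl 4-methoxybenzoate | COc1ccc(C(=O)O[C@H]2CC(C)=CC[C@@]3(C)[C@@H](OC(C)=O)C[C@@](O)(C(C)C)[C@H]23)cc1 | intermediate
20 | 2α-acetoxy-4β-hydroxy-10-oxodauc-8-en-6α-yl 4-methoxybenzoate | COc1ccc(C(=O)O[C@H]2CC(C)=CC(=O)[C@@]3(C)[C@@H](OC(C)=O)C[C@@](O)(C(C)C)[C@H]23)cc1 | intermediate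
21 | 2α-acetoxy-4β,10β-dihydroxydauc-8-en-6α-yl 4-methoxybenzoate (CNP0261832.1) | COc1ccc(C(=O)O[C@H]2CC(C)=C[C@H](O)[C@@]3(C)[C@@H](OC(C)=O)C[C@@](O)(C(C)C)[C@H]23)cc1 | target

## Step count and risks

Total step count: 11. Longest linear sequence: 10 steps (steps 1 and 3 to 11; step 2 is a one-step side branch).

The three steps most likely to fail:

**Step 6 (the proposed new method).** The risks are retro-addition at the fully substituted carbon, vinylogous retro-aldol loss of the C6 side chain, and C5 epimerisation under base. The fallback uses known, irreversible C–O chemistry; it sets out from 11 and comes back at 14. The lithium alkoxide of 11 directs a nucleophilic (Weitz–Scheffer) epoxidation with preformed LiOOt-Bu (THF, −20 °C) to the β face, giving the 3β,4β-epoxy ketone F2. SmI2 (THF/MeOH, −90 °C) cleaves the C3–O bond to give the 4β-hydroxy ketone F3. p-Anisaldehyde dimethyl acetal with PPTS (CH2Cl2, 23 °C) then closes the acetal to 14.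

**Step 3.** The risks are low reactivity or selectivity of ZnMe2 in the conjugate addition and poor C6 selectivity or isomerisation of 5 in the zinc aldol. The fallback separates the two events; it sets out from 3 and comes back at 7. CuBr·SMe2 (5 mol%) with a Josiphos-type ferrocenyl diphosphine (antipode chosen for the same methyl sense), MeMgBr and TMSCl in t-BuOMe at −75 °C give the trimethylsilyl enol ether F1. MeLi (THF, −78 °C) releases the lithium enolate, which adds to 5 at −78 °C through the closed transition state to give 7.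

**Step 10.** The risks are competing oxidation at C7 or the C8 methyl and over-oxidation. The fallback builds the enone by transposition; it sets out from 19 and comes back at 20. mCPBA (CH2Cl2, 0 °C) gives the 8,9-epoxide F4 (α drawn; either face converges). NaSePh (from (PhSe)2 and NaBH4, EtOH) opens it at C9 to the 8-hydroxy-9-phenylselenide F5. H2O2 (THF, 0 to 23 °C) oxidises the selenide, and syn-elimination toward C10 gives the tertiary allylic alcohol F6. Pyridinium chlorochromate [C5H5NH][CrO3Cl] (CH2Cl2, 23 °C) effects the oxidative 1,3-transposition (Babler–Dauben) to 20.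

## Further compounds

F1 | step 3 | (4R)-4,8,8-trimethyl-2-(trimethylsilyloxy)-6,10-dioxaspiro[4.5]dec-2-ene | C[Si](C)(C)OC1=C[C@@H](C)C2(C1)OCC(C)(C)CO2
F2 | step 6 | 3β,4β-epoxy ketone from 11 (epoxide cis to the C6 side chain) | C=C(C)C[C@H](O)[C@H]1[C@@]2(C(C)C)O[C@H]2C(=O)[C@]1(C)CC=C
F3 | step 6 | 4β-hydroxy ketone (C4 tertiary alcohol, C6 secondary alcohol, C2 ketone) | C=C(C)C[C@H](O)[C@H]1[C@](O)(C(C)C)CC(=O)[C@]1(C)CC=C
F4 | step 10 | 8α,9α-epoxide of 19 | COc1ccc(C(=O)O[C@H]2C[C@@]4(C)O[C@H]4C[C@@]3(C)[C@@H](OC(C)=O)C[C@@](O)(C(C)C)[C@H]23)cc1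
F5 | step 10 | 8α-hydroxy-9β-(phenylselanyl) derivative of 19 | COc1ccc(C(=O)O[C@H]2C[C@@](C)(O)[C@H]([Se]c4ccccc4)C[C@@]3(C)[C@@H](OC(C)=O)C[C@@](O)(C(C)C)[C@H]23)cc1
F6 | step 10 | 2α-acetoxy-4β,8α-dihydroxydauc-9-en-6α-yl 4-methoxybenzoate | COc1ccc(C(=O)O[C@H]2C[C@@](C)(O)C=C[C@@]3(C)[C@@H](OC(C)=O)C[C@@](O)(C(C)C)[C@H]23)cc1
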